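(The readings were generated by integration from invented constants.)

Maple and elm carry the same 17 mM of added ligand as the four new flasks, so I read them for one question: what would have to be true for the hot dusk to end above the cold midnight?

| setting | maple | elm | ash | summer | dusk | midnight | autumn |
|---|---|---|---|---|---|---|---|
| left-handed substrate | 0.80 M | 0.80 M | 0.80 M | 0.80 M | 0.80 M | 0.80 M | 0.80 M |
| right-handed substrate | 0.80 M | 0.80 M | 0.80 M | 0.80 M | 0.80 M | 0.80 M | 0.80 M |
| gas | 45 mM (held) | 45 mM (held) | 45 mM (held) | 45 mM (held) | 45 mM (held) | 45 mM (held) | 45 mM (held) |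
| catalyst | 10 mM | 22 mM | 15 mM | 15 mM | 15 mM | 15 mM | 15 mM |
| added ligand | 17 mM | 17 mM | 26 mM | 17 mM | 17 mM | 17 mM | 17 mM |
| temperature | 69 °C | 110 °C | 69 °C | 100 °C | 125 °C | 50 °C | 75 °C |
| remark | run made earlier | run made earlier | run made earlier |  |  |  |  |
| time |  |  |  | 3.0 h | 3.0 h | 3.0 h | 3.0 h |

| run | time / h | left-handed product / % | right-handed product / % | left-handed substrate / % |
|---|---|---|---|---|
| maple | 3.00 | 50.6 | 2.3 | 1.1 |
| maple | 6.00 | 49.5 | 7.0 | 0 |
| maple | 10.0 | 51.2 | 10.3 | 0.4 |
| maple | 12.0 | 52.2 | 13.3 | 0.8 |
| maple | 15.0 | 49.7 | 16.1 | 0.7 |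
| maple | 20.0 | 51.1 | 20.1 | 1.4 |
| elm | 0.167 | 49.2 | 1.7 | 0 |
| elm | 0.333 | 49.2 | 6.1 | 0.4 |
| elm | 0.500 | 50.0 | 10.2 | 0 |
| elm | 0.833 | 51.1 | 11.0 | 0 |
| elm | 1.33 | 50.1 | 18.9 | 0 |
| elm | 2.50 | 50.7 | 27.7 | 1.5 |
| ash | 1.33 | 46.4 | 2.0 | 2.8 |
| ash | 2.50 | 49.5 | 4.3 | 0 |
| ash | 5.00 | 50.6 | 9.6 | 0 |
| ash | 10.0 | 50.3 | 12.9 | 0 |
| ash | 20.0 | 50.8 | 23.9 | 0 |

(scatter of a reading: 1 percentage point)

- catalyst is single-handed; left-handed substrate and right-handed substrate are mirror images of each other, charged as a racemate, each of them at the stated concentration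
- at the start none of the gas is in solution
- an excess is the difference of the two amounts in percent of their sum
- an excess is below zero if the other one leads

* the flask that comes out highest in excess of left-handed product over right-handed product, or "all alike" when all lie within 1.5 percentage points (summer / dusk / midnight / autumn / all alike)
* excess of left-handed product over right-handed product at the end, summer
* excess of left-handed product over right-handed product at the end, dusk
* excess of left-handed product over right-handed product at the end, midnight
* excess of left-handed product over right-handed product at the end, autumn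

In ash the left-handed substrate reads 0 % at 2.50 h, with left-handed product at 49.5 %. After that, I take it, the excess moves with the right-handed product. With the gas held and the catalyst taken as constant, the one concentration in the rate is c(right-handed substrate), so this is a pseudo-first-order creep with a constant k. If x is the fraction of right-handed substrate left, the excess is x divided by 2 minus x, and it falls as k times time grows.

Summer, dusk, midnight and autumn share 3.0 h, 15 mM of catalyst and 17 mM of added ligand, so in this reckoning dusk ending above midnight needs k to fall on heating. From the last readings, maple gives 0.0257 h⁻¹ and elm gives 0.323 h⁻¹. Per catalyst charged, elm stands 5.71 times above maple, so the opposite outcome is far off. That ratio gives the creep energy, 46.3 kJ mol⁻¹, the slope of ln k per catalyst against inverse temperature, times the gas constant.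

At 15 mM of catalyst, k at maple's temperature is 0.0386 h⁻¹. My reckoning then gives 0.381 h⁻¹ for dusk and 0.0148 h⁻¹ for midnight. Taking left-handed product as complete, that means 19.0 % for dusk. For midnight the same assumption gives 91.7 %, and I hold it loosely there: ash still reads 2.8 % left-handed substrate at 1.33 h.

The forecast names midnight, with 93 % there, 78 % for autumn, 47 % for summer and 28 % for dusk (range 15 % to 40 %); its dusk figure differs from mine. Its verdict: “The coolest flask comes out highest.”

Summer gives 46.1 %, autumn 73.4 %, dusk 20.7 %, midnight 90.2 %, and midnight stands highest.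

    partner + catalyst + left-handed substrate → catalyst + left-handed product (k = 0.940 M⁻² s⁻¹, Ea = 47.0 kJ mol⁻¹)
    partner + catalyst + right-handed substrate → catalyst + right-handed product (k = 0.0150 M⁻² s⁻¹, Ea = 40.0 kJ mol⁻¹)
    partner → decomposed reagent (k = 6.80 × 10⁻⁵ s⁻¹, Ea = 93.0 kJ mol⁻¹)
    gas ⇌ partner, rate k4*(csat - [partner]) (kL = 0.850 s⁻¹)
    catalyst + added ligand ⇌ idle complex, settled at all times (K = 130 M⁻¹, ΔH = −13.0 kJ mol⁻¹)
    (constants at 50 °C)

At 3.00 h dusk holds 32.8 % right-handed product beside 50.0 % left-handed product. Carried to midnight left for 30.0 h, the creep energy gives 47.2 %, and that flask stands at 43.2 %.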